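**Assumption:** the SMILES is read as ent-fisetinidol-(4α→6)-ent-fisetinidol-(4α→8)-catechin-(6→4α)-ent-fisetinidol, i.e. three (2S,3R)-2,3-trans-3,4-cis 5-deoxy units (unit A on C6 of unit B, unit B on C8 and unit D on C6 of the (2R,3S)-catechin unit C); 3',4'-bis(benzyloxy)acetophenone is taken as a catalogue chemical.

## Retrosynthetic overview

1. Target ⇐ hydrogenolysis of its undeca-O-benzyl ether; unit C is bought as (+)-catechin, so only the three pyran rings (ring C of units A, B and D) are built.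
2. Each ent-fisetinidol unit ⇐ one enantiopure retro-chalcone epoxide (ring A–CH(O)CH–CO–ring B). An arene carbon opens the benzylic epoxide carbon with inversion (fixes C3, sets C4 cis to 3-OH); ketone reduction/deacylation and phenol-to-benzylic-carbon closure then set C2 trans.
3. Key step: units A and D together – double arylation at catechin C6 and at C6 of unit B, then one reduction/closure operation that forms two pyran rings.
4. Before that: unit B alone on C8 of tetra-O-benzylcatechin (first pyran ring), then 7-O-benzylation.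
5. Epoxide ⇐ BF3 aldol of 2,4-bis(pivaloyloxy)benzaldehyde with 3',4'-bis(benzyloxy)acetophenone, then La/BINOL epoxidation. Ring order: ring C of unit B, then ring C of units A and D in one operation.

## Route

Step 1
Reactants: 1 (+)-catechin
Product: 2 5,7,3',4'-tetra-O-benzyl-(+)-catechin
Conditions: BnBr (4.4 equiv), K2CO3, DMF, 0 °C to rt
Reagents that add atoms: benzyl bromide BrCc1ccccc1
Why: Williamson etherification alkylates the four phenols but not the secondary 3-OH, which later prevents any catechin oxygen from closing a ring and leaves C8 as the most nucleophilic carbon; no stereocentre is touched.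

Step 2
Reactants: 3 2,4-dihydroxybenzaldehyde
Product: 4 2,4-bis(pivaloyloxy)benzaldehyde
Conditions: PivCl (2.4 equiv), Et3N, DMAP (cat.), CH2Cl2, 0 °C to rt
Reagents that add atoms: pivaloyl chloride CC(C)(C)C(=O)Cl
Why: DMAP-catalysed O-acylation gives hindered aryl esters that make ring A electron-poor (stable epoxide, SN2-type opening later), survive Lewis acid and peroxide, and are removed without an extra step by the later LiAlH4 reduction.

Step 3
Reactants: 4 2,4-bis(pivaloyloxy)benzaldehyde; 5 3',4'-bis(benzyloxy)acetophenone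
Product: 6 (E)-1-[3,4-bis(benzyloxy)phenyl]-3-[2,4-bis(pivaloyloxy)phenyl]prop-2-en-1-one
Conditions: BF3·OEt2 (0.5 equiv), 1,4-dioxane, rt
Reagents that add atoms: none
Why: Lewis-acid-mediated Claisen–Schmidt (crossed aldol) condensation works without hydroxide, so the aryl pivalates and benzyl ethers survive, and dehydration gives the conjugated E-enone under thermodynamic control.

Step 4
Reactants: 6 (E)-1-[3,4-bis(benzyloxy)phenyl]-3-[2,4-bis(pivaloyloxy)phenyl]prop-2-en-1-one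
Product: 7 [3,4-bis(benzyloxy)phenyl][(2R,3S)-3-[2,4-bis(pivaloyloxy)phenyl]oxiran-2-yl]methanone
Conditions: La(O-iPr)3 (5 mol %), (S)-BINOL (5 mol %; the antipode that gives (2R,3S)-chalcone oxide from chalcone), Ph3As=O (5 mol %), TBHP (1.5 equiv, decane), 4 Å molecular sieves, THF, rt; recrystallise
Reagents that add atoms: tert-butyl hydroperoxide CC(C)(C)OO
Why: Catalytic asymmetric nucleophilic (Weitz–Scheffer-type) epoxidation, in which conjugate addition of the lanthanum-bound tert-butylperoxide inside the BINOL pocket and ring closure set both epoxide carbons (trans from the E-alkene, 2R,3S by catalyst control) under non-aqueous, non-hydroxide conditions that spare the pivalates.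

Step 5
Reactants: 2 5,7,3',4'-tetra-O-benzyl-(+)-catechin; 7 [3,4-bis(benzyloxy)phenyl][(2R,3S)-3-[2,4-bis(pivaloyloxy)phenyl]oxiran-2-yl]methanone
Product: 8 (2R,3S)-1-[3,4-bis(benzyloxy)phenyl]-3-[2,4-bis(pivaloyloxy)phenyl]-2-hydroxy-3-(5,7,3',4'-tetra-O-benzylcatechin-8-yl)propan-1-one
Conditions: 2 (2 equiv), Sc(OTf)3 (10 mol %), (CF3)2CHOH/CH2Cl2 (1:1), −20 to 0 °C
Reagents that add atoms: none
Why: Proposed new method: a Lewis acid/hexafluoroisopropanol-activated Friedel–Crafts opening of the α,β-epoxy ketone at its benzylic carbon by C8 of 2 (closest known chemistry: stereoinvertive fluoroalcohol-promoted arylation of styrene oxides and Lewis-acid opening of chalcone epoxides at the β-carbon by thiols and indoles), in which the electron-poor bis(pivaloyloxy)phenyl ring and the adjacent ketone disfavour a free benzylic cation and acyl shift so the arene attacks from the back (inversion at the future C4, the carbinol carbon = future C3 untouched), which for a trans-epoxide gives the 3,4-cis relationship once the ring is closed, with C8 preferred over C6 as usual for benzylated catechin nucleophiles.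

Step 6
Reactants: 8 (2R,3S)-1-[3,4-bis(benzyloxy)phenyl]-3-[2,4-bis(pivaloyloxy)phenyl]-2-hydroxy-3-(5,7,3',4'-tetra-O-benzylcatechin-8-yl)propan-1-one
Product: 10 3',4'-di-O-benzyl-ent-fisetinidol-(4α→8)-5,7,3',4'-tetra-O-benzylcatechin, via deacylated propane-1,2-diol 9 (not isolated)
Conditions: LiAlH4, THF, −20 to 0 °C; aq. HCl quench; then 2 M HCl, MeOH/THF, rt
Reagents that add atoms: none
Why: LiAlH4 reduces the ketone and cleaves both aryl pivalates, then acid ionises the para-benzyloxybenzylic carbinol (both epimers give the same cation) and the ortho-phenol of ring A closes the pyran ring (acid-catalysed cyclodehydration of a 1-aryl-3-(2-hydroxyphenyl)propane-1,2-diol) through the chair with 2-aryl and 3-OH equatorial and the 4-aryl axial, giving the 2,3-trans (2S) ring; no catechin oxygen can compete because all are benzyl ethers.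

Step 7
Reactants: 10 3',4'-di-O-benzyl-ent-fisetinidol-(4α→8)-5,7,3',4'-tetra-O-benzylcatechin
Product: 11 7,3',4'-tri-O-benzyl-ent-fisetinidol-(4α→8)-5,7,3',4'-tetra-O-benzylcatechin
Conditions: BnBr (1.2 equiv), K2CO3, DMF, rt
Reagents that add atoms: benzyl bromide BrCc1ccccc1
Why: Williamson etherification of the only phenol keeps ring A of unit B electron-rich for the next arylation but removes the one oxygen (ortho to C6) that could otherwise close the wrong pyran ring in step 9.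

Step 8
Reactants: 11 7,3',4'-tri-O-benzyl-ent-fisetinidol-(4α→8)-5,7,3',4'-tetra-O-benzylcatechin; 7 [3,4-bis(benzyloxy)phenyl][(2R,3S)-3-[2,4-bis(pivaloyloxy)phenyl]oxiran-2-yl]methanone
Product: 12 bis(α-hydroxy ketone): 11 carrying at catechin C6 and at C6 of the ent-fisetinidol unit the 3-[3,4-bis(benzyloxy)phenyl]-1-[2,4-bis(pivaloyloxy)phenyl]-2-hydroxy-3-oxopropyl chain (both chains configured as in 8)
Conditions: 7 (2.4 equiv), Sc(OTf)3 (20 mol %), (CF3)2CHOH/CH2Cl2 (1:1), 0 °C to rt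
Reagents that add atoms: none
Why: Proposed new method: the stereoinvertive Friedel–Crafts epoxide arylation of step 5 run twice in one flask (closest known chemistry as in step 5), relying on the two most nucleophilic CH carbons of 11 being catechin C6 (trialkoxyarene type) and C6 of unit B (para to O1, ortho to 7-OBn), while the dibenzyloxyphenyl rings are far less nucleophilic and C8 of unit B is flanked on both sides; each backside attack sets a new C4 centre cis to its C3 oxygen.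

Step 9
Reactants: 12 bis(α-hydroxy ketone)
Product: 14 undeca-O-benzyl ether of the target (free 7-OH on units A and D), via deacylated bis(propane-1,2-diol) 13 (not isolated)
Conditions: LiAlH4, THF, −20 to 0 °C; aq. HCl quench; then 2 M HCl, MeOH/THF (2 mM), rt
Reagents that add atoms: none
Why: Twofold version of step 6 in which both ketones are reduced, all four pivalates are cleaved, and the two independent acid-catalysed cyclodehydrations close ring C of unit A and ring C of unit D in one operation, each by its own freed ortho-phenol (the neighbouring oxygens on unit B and catechin are benzyl ethers) and each through the chair that places 2-aryl and 3-OH equatorial, giving both new C2 centres 2,3-trans (2S).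

Step 10
Reactants: 14 undeca-O-benzyl ether of the target
Product: 15 ent-fisetinidol-(4α→6)-ent-fisetinidol-(4α→8)-catechin-(6→4α)-ent-fisetinidol (CNP0126838.1)
Conditions: H2 (1 atm), Pd(OH)2/C, THF/MeOH/H2O, rt
Reagents that add atoms: none
Why: Catalytic hydrogenolysis removes all eleven benzyl ethers under neutral conditions that leave the flavan C2–O1 and C4–aryl bonds intact, as in standard proanthocyanidin debenzylations; no stereocentre is touched.

## Compound list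

1 | (+)-catechin (2R,3S) | O[C@H]1Cc2c(O)cc(O)cc2O[C@@H]1c1ccc(O)c(O)c1 | starting material

2 | 5,7,3',4'-tetra-O-benzyl-(+)-catechin | O[C@H]1Cc2c(OCc3ccccc3)cc(OCc3ccccc3)cc2O[C@@H]1c1ccc(OCc2ccccc2)c(OCc2ccccc2)c1 | intermediate

3 | 2,4-dihydroxybenzaldehyde | O=Cc1ccc(O)cc1O | starting material

4 | 2,4-bis(pivaloyloxy)benzaldehyde | O=Cc1ccc(OC(=O)C(C)(C)C)cc1OC(=O)C(C)(C)C | intermediate

5 | 3',4'-bis(benzyloxy)acetophenone | CC(=O)c1ccc(OCc2ccccc2)c(OCc2ccccc2)c1 | starting material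

6 | (E)-1-[3,4-bis(benzyloxy)phenyl]-3-[2,4-bis(pivaloyloxy)phenyl]prop-2-en-1-one | O=C(/C=C/c1ccc(OC(=O)C(C)(C)C)cc1OC(=O)C(C)(C)C)c1ccc(OCc2ccccc2)c(OCc2ccccc2)c1 | intermediate

7 | [3,4-bis(benzyloxy)phenyl][(2R,3S)-3-[2,4-bis(pivaloyloxy)phenyl]oxiran-2-yl]methanone (trans) | O=C(c1ccc(OCc2ccccc2)c(OCc2ccccc2)c1)[C@@H]1O[C@H]1c1ccc(OC(=O)C(C)(C)C)cc1OC(=O)C(C)(C)C | intermediate

8 | (2R,3S)-1-[3,4-bis(benzyloxy)phenyl]-3-[2,4-bis(pivaloyloxy)phenyl]-2-hydroxy-3-(5,7,3',4'-tetra-O-benzylcatechin-8-yl)propan-1-one | CC(C)(C)C(=O)Oc1ccc(c(OC(=O)C(C)(C)C)c1)[C@H]([C@@H](O)C(=O)c1ccc(OCc2ccccc2)c(OCc2ccccc2)c1)c1c(OCc2ccccc2)cc(OCc2ccccc2)c2c1O[C@H](c1ccc(OCc3ccccc3)c(OCc3ccccc3)c1)[C@@H](O)C2 | intermediate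

9 | 1-[3,4-bis(benzyloxy)phenyl]-3-(2,4-dihydroxyphenyl)-3-(5,7,3',4'-tetra-O-benzylcatechin-8-yl)propane-1,2-diol (C1 epimers; C2 and C3 as in 8) | Oc1ccc(c(O)c1)[C@H]([C@@H](O)C(O)c1ccc(OCc2ccccc2)c(OCc2ccccc2)c1)c1c(OCc2ccccc2)cc(OCc2ccccc2)c2c1O[C@H](c1ccc(OCc3ccccc3)c(OCc3ccccc3)c1)[C@@H](O)C2 | intermediate

10 | 3',4'-di-O-benzyl-ent-fisetinidol-(4α→8)-5,7,3',4'-tetra-O-benzylcatechin (upper unit 2S,3R, 2,3-trans-3,4-cis, free 7-OH) | Oc1ccc2c(c1)O[C@@H](c1ccc(OCc3ccccc3)c(OCc3ccccc3)c1)[C@H](O)[C@@H]2c1c(OCc2ccccc2)cc(OCc2ccccc2)c2c1O[C@H](c1ccc(OCc3ccccc3)c(OCc3ccccc3)c1)[C@@H](O)C2 | intermediate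

11 | 7,3',4'-tri-O-benzyl-ent-fisetinidol-(4α→8)-5,7,3',4'-tetra-O-benzylcatechin | c1ccc(cc1)COc1ccc2c(c1)O[C@@H](c1ccc(OCc3ccccc3)c(OCc3ccccc3)c1)[C@H](O)[C@@H]2c1c(OCc2ccccc2)cc(OCc2ccccc2)c2c1O[C@H](c1ccc(OCc3ccccc3)c(OCc3ccccc3)c1)[C@@H](O)C2 | intermediate

12 | bis(α-hydroxy ketone): 11 with the 3-[3,4-bis(benzyloxy)phenyl]-1-[2,4-bis(pivaloyloxy)phenyl]-2-hydroxy-3-oxopropyl chain at catechin C6 and at C6 of unit B (carbinol carbons R, benzylic carbons formed with inversion, as in 8) | CC(C)(C)C(=O)Oc1ccc(c(OC(=O)C(C)(C)C)c1)[C@H]([C@@H](O)C(=O)c1ccc(OCc2ccccc2)c(OCc2ccccc2)c1)c1cc2c(cc1OCc3ccccc3)O[C@@H](c1ccc(OCc3ccccc3)c(OCc3ccccc3)c1)[C@H](O)[C@@H]2c1c(OCc2ccccc2)c([C@@H]([C@@H](O)C(=O)c2ccc(OCc3ccccc3)c(OCc3ccccc3)c2)c2ccc(OC(=O)C(C)(C)C)cc2OC(=O)C(C)(C)C)c(OCc2ccccc2)c2c1O[C@H](c1ccc(OCc3ccccc3)c(OCc3ccccc3)c1)[C@@H](O)C2 | intermediate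

13 | bis(propane-1,2-diol) from 12: both ketones reduced (carbinol epimers), all four pivalates removed | Oc1ccc(c(O)c1)[C@H]([C@@H](O)C(O)c1ccc(OCc2ccccc2)c(OCc2ccccc2)c1)c1cc2c(cc1OCc3ccccc3)O[C@@H](c1ccc(OCc3ccccc3)c(OCc3ccccc3)c1)[C@H](O)[C@@H]2c1c(OCc2ccccc2)c([C@@H]([C@@H](O)C(O)c2ccc(OCc3ccccc3)c(OCc3ccccc3)c2)c2ccc(O)cc2O)c(OCc2ccccc2)c2c1O[C@H](c1ccc(OCc3ccccc3)c(OCc3ccccc3)c1)[C@@H](O)C2 | intermediate

14 | undeca-O-benzyl ether of the target: 3',4'-di-O-benzyl (unit A), 7,3',4'-tri-O-benzyl (unit B), 5,7,3',4'-tetra-O-benzyl (catechin), 3',4'-di-O-benzyl (unit D); all ent-fisetinidol units 2S,3R, 2,3-trans-3,4-cis | Oc1ccc2c(c1)O[C@@H](c1ccc(OCc3ccccc3)c(OCc3ccccc3)c1)[C@H](O)[C@@H]2c1cc2c(cc1OCc3ccccc3)O[C@@H](c1ccc(OCc3ccccc3)c(OCc3ccccc3)c1)[C@H](O)[C@@H]2c1c(OCc2ccccc2)c([C@@H]2c3ccc(O)cc3O[C@@H](c3ccc(OCc4ccccc4)c(OCc4ccccc4)c3)[C@@H]2O)c(OCc2ccccc2)c2c1O[C@H](c1ccc(OCc3ccccc3)c(OCc3ccccc3)c1)[C@@H](O)C2 | intermediate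

15 | ent-fisetinidol-(4α→6)-ent-fisetinidol-(4α→8)-catechin-(6→4α)-ent-fisetinidol (CNP0126838.1) | Oc1ccc2c(c1)O[C@@H](c1ccc(O)c(O)c1)[C@H](O)[C@@H]2c1cc2c(cc1O)O[C@@H](c1ccc(O)c(O)c1)[C@H](O)[C@@H]2c1c(O)c([C@@H]2c3ccc(O)cc3O[C@@H](c3ccc(O)c(O)c3)[C@@H]2O)c(O)c2c1O[C@H](c1ccc(O)c(O)c1)[C@@H](O)C2 | target

## Step count and risks

Total steps: 10. Longest linear sequence: 9 (steps 2 to 10, from 2,4-dihydroxybenzaldehyde).

**Step 8 (double arylation).** Risks: the ring-B site may lag behind catechin C6, forcing may alkylate C8 of unit B or a dibenzyloxyphenyl ring, and the ortho-pivalate could take part and erode inversion. Fallback, from 11 back to 14: run the arylations one at a time so that each has a single competent site. Treat 11 with 1.0 equiv of 7 at −20 °C under the same catalyst to get the catechin-C6 mono-adduct F3. LiAlH4 then HCl/MeOH (as in step 6) closes ring C of unit D and gives the trimer with a free 7-OH on unit D, F4. PivCl/Et3N at 0 °C turns that phenol into the electron-poor D-ring 7-O-pivalate F5, which switches ring A of unit D off as a nucleophile. A second arylation with 7 can then only go to C6 of unit B and gives the mono-adduct F6. LiAlH4 (which also removes the extra pivalate) followed by HCl/MeOH closes ring C of unit A and returns to 14.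

**Step 5 (first epoxide arylation).** Risks: 1,2-acyl (Meinwald-type) shift of the activated epoxy ketone, partial loss of inversion, and a sluggish reaction of the deactivated epoxide. Fallback, from 7 back to 10: close ring C first and accept a separation at C4. NaBH4 in MeOH/THF at −20 °C reduces 7 to the epoxy alcohol F1. LiOH in THF/water removes both pivalates; the para-phenoxide opens the epoxide through a quinone methide that takes up water at C4, and acidification to pH 3 closes the pyran ring to 3',4'-di-O-benzyl-ent-leucofisetinidin F2 (2S,3R, both C4 epimers). F2 and 2 (3 equiv) with catalytic TsOH·H2O in dioxane couple at C8 through the flavan-4-yl cation (the classical flavan-3,4-diol condensation). This gives 3,4-trans and 3,4-cis dimers; the 3,4-cis isomer, isolated by chromatography, is 10.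

**Step 9 (double ring closure).** Risks: 2,3-cis closure at either of the two new C2 centres, and hydride (pinacol-type) shift in the benzylic cation. Fallback, from 12 back to 14: replace the SN1 closure by a catalyst-controlled reduction followed by an invertive closure. Noyori-type transfer hydrogenation with RuCl[(S,S)-TsDPEN](p-cymene) and HCO2H/Et3N reduces both aryl ketones to the (R)-carbinols, giving the bis(syn-diol) tetrapivalate F7. K2CO3/MeOH removes the four pivalates to give the syn,syn tetraphenol F8. HC(OEt)3 with PPTS in 1,2-dichloroethane (rt, then 60 °C) converts each syn-diol into a cyclic orthoformate; its dioxolanylium ion is opened at the benzylic carbon by the ortho-phenol with inversion, giving the 2,3-trans bis(3-O-formate) F9. K2CO3/MeOH removes the formates and returns to 14.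

## Further compounds

F1 | step 5 | [3,4-bis(benzyloxy)phenyl][3-[2,4-bis(pivaloyloxy)phenyl]oxiran-2-yl]methanol (epoxide configured as in 7, carbinol epimers) | OC(c1ccc(OCc2ccccc2)c(OCc2ccccc2)c1)[C@@H]1O[C@H]1c1ccc(OC(=O)C(C)(C)C)cc1OC(=O)C(C)(C)C

F2 | step 5 | (2S,3R)-2-[3,4-bis(benzyloxy)phenyl]chromane-3,4,7-triol (2,3-trans, both C4 epimers) | Oc1ccc2c(c1)O[C@@H](c1ccc(OCc3ccccc3)c(OCc3ccccc3)c1)[C@H](O)C2O

F3 | step 8 | mono-adduct of 11 and 7 at catechin C6 (chain configured as in 8) | c1ccc(cc1)COc1ccc2c(c1)O[C@@H](c1ccc(OCc3ccccc3)c(OCc3ccccc3)c1)[C@H](O)[C@@H]2c1c(OCc2ccccc2)c([C@@H]([C@@H](O)C(=O)c2ccc(OCc3ccccc3)c(OCc3ccccc3)c2)c2ccc(OC(=O)C(C)(C)C)cc2OC(=O)C(C)(C)C)c(OCc2ccccc2)c2c1O[C@H](c1ccc(OCc3ccccc3)c(OCc3ccccc3)c1)[C@@H](O)C2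

F4 | step 8 | 7,3',4'-tri-O-benzyl-ent-fisetinidol-(4α→8)-5,7,3',4'-tetra-O-benzylcatechin-(6→4α)-3',4'-di-O-benzyl-ent-fisetinidol (free 7-OH on unit D) | c1ccc(cc1)COc1ccc2c(c1)O[C@@H](c1ccc(OCc3ccccc3)c(OCc3ccccc3)c1)[C@H](O)[C@@H]2c1c(OCc2ccccc2)c([C@@H]2c3ccc(O)cc3O[C@@H](c3ccc(OCc4ccccc4)c(OCc4ccccc4)c3)[C@@H]2O)c(OCc2ccccc2)c2c1O[C@H](c1ccc(OCc3ccccc3)c(OCc3ccccc3)c1)[C@@H](O)C2

F5 | step 8 | 7-O-pivalate (unit D) of F4 | c1ccc(cc1)COc1ccc2c(c1)O[C@@H](c1ccc(OCc3ccccc3)c(OCc3ccccc3)c1)[C@H](O)[C@@H]2c1c(OCc2ccccc2)c([C@@H]2c3ccc(OC(=O)C(C)(C)C)cc3O[C@@H](c3ccc(OCc4ccccc4)c(OCc4ccccc4)c3)[C@@H]2O)c(OCc2ccccc2)c2c1O[C@H](c1ccc(OCc3ccccc3)c(OCc3ccccc3)c1)[C@@H](O)C2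

F6 | step 8 | mono-adduct of F5 and 7 at C6 of unit B (chain configured as in 8) | CC(C)(C)C(=O)Oc1ccc(c(OC(=O)C(C)(C)C)c1)[C@H]([C@@H](O)C(=O)c1ccc(OCc2ccccc2)c(OCc2ccccc2)c1)c1cc2c(cc1OCc3ccccc3)O[C@@H](c1ccc(OCc3ccccc3)c(OCc3ccccc3)c1)[C@H](O)[C@@H]2c1c(OCc2ccccc2)c([C@@H]2c3ccc(OC(=O)C(C)(C)C)cc3O[C@@H](c3ccc(OCc4ccccc4)c(OCc4ccccc4)c3)[C@@H]2O)c(OCc2ccccc2)c2c1O[C@H](c1ccc(OCc3ccccc3)c(OCc3ccccc3)c1)[C@@H](O)C2

F7 | step 9 | bis(syn-diol) tetrapivalate from 12 (both new carbinols R) | CC(C)(C)C(=O)Oc1ccc(c(OC(=O)C(C)(C)C)c1)[C@H]([C@@H](O)[C@H](O)c1ccc(OCc2ccccc2)c(OCc2ccccc2)c1)c1cc2c(cc1OCc3ccccc3)O[C@@H](c1ccc(OCc3ccccc3)c(OCc3ccccc3)c1)[C@H](O)[C@@H]2c1c(OCc2ccccc2)c([C@@H]([C@@H](O)[C@H](O)c2ccc(OCc3ccccc3)c(OCc3ccccc3)c2)c2ccc(OC(=O)C(C)(C)C)cc2OC(=O)C(C)(C)C)c(OCc2ccccc2)c2c1O[C@H](c1ccc(OCc3ccccc3)c(OCc3ccccc3)c1)[C@@H](O)C2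

F8 | step 9 | syn,syn tetraphenol (the single carbinol diastereomer of 13 with both carbinols R) | Oc1ccc(c(O)c1)[C@H]([C@@H](O)[C@H](O)c1ccc(OCc2ccccc2)c(OCc2ccccc2)c1)c1cc2c(cc1OCc3ccccc3)O[C@@H](c1ccc(OCc3ccccc3)c(OCc3ccccc3)c1)[C@H](O)[C@@H]2c1c(OCc2ccccc2)c([C@@H]([C@@H](O)[C@H](O)c2ccc(OCc3ccccc3)c(OCc3ccccc3)c2)c2ccc(O)cc2O)c(OCc2ccccc2)c2c1O[C@H](c1ccc(OCc3ccccc3)c(OCc3ccccc3)c1)[C@@H](O)C2

F9 | step 9 | bis(3-O-formate) of 14 (formates on units A and D) | Oc1ccc2c(c1)O[C@@H](c1ccc(OCc3ccccc3)c(OCc3ccccc3)c1)[C@H](OC=O)[C@@H]2c1cc2c(cc1OCc3ccccc3)O[C@@H](c1ccc(OCc3ccccc3)c(OCc3ccccc3)c1)[C@H](O)[C@@H]2c1c(OCc2ccccc2)c([C@@H]2c3ccc(O)cc3O[C@@H](c3ccc(OCc4ccccc4)c(OCc4ccccc4)c3)[C@@H]2OC=O)c(OCc2ccccc2)c2c1O[C@H](c1ccc(OCc3ccccc3)c(OCc3ccccc3)c1)[C@@H](O)C2
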